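The route cuts the γ-lactone ring at two bonds, C2–C3 and O–C4, which end on the ring-fusion atoms C3 and C4 that this ring shares with the tetrahydrofuran ring. An excited glyoxylate C=O can add across a C3=C4 enol ether at exactly these positions, so one Paternò–Büchi reaction closes a cis-fused oxetane, makes both bonds and sets C3 and C4. Oxetane strain then lets SmI2 break C2–O, and the freed C4 oxygen closes the lactone. The precursor is the (R)-2-(silyloxymethyl)-2,4-dimethyl-2,3-dihydrofuran 10, whose C6 centre comes intact from (S)-2-methylglycidol; the C7–C18 chain is attached afterwards.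

Key step: step 6

Remark: atoms carry the target numbering (C1 lactone carbonyl, C2, ring-fusion C3–H and C4–CH3, C5, quaternary C6, chain C7–C18). With the C6 arrangement the target needs, dihydrofuran 10 has the R descriptor (CH2O outranks the ring CH2), although no bond at C6 is made or broken after (S)-2-methylglycidol. For the same formal reason the descriptor returns to S in step 13.

**Step 1**
Reactants: 1 (S)-2-methylglycidol
Product: 2 (R)-tert-butyl[(2-methyloxiran-2-yl)methoxy]diphenylsilane
Conditions: TBDPSCl, imidazole, DMF, 0 °C → rt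
Reagents that add atoms: tert-butyl(chloro)diphenylsilane, CC(C)(C)[Si](Cl)(c1ccccc1)c1ccccc1
Why: Imidazole-promoted silylation of the primary alcohol leaves the epoxide and C6 untouched and installs a bulky group that has no easily abstracted hydrogen and is transparent above 300 nm, as the photochemical step requires.

**Step 2**
Reactants: 2 (R)-tert-butyl[(2-methyloxiran-2-yl)methoxy]diphenylsilane; 3 isopropenylmagnesium bromide
Product: 4 (2R)-1-{[tert-butyl(diphenyl)silyl]oxy}-2,4-dimethylpent-4-en-2-ol
Conditions: CuI (10 mol%), THF, −30 → 0 °C; aq. NH4Cl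
Reagents that add atoms: none
Why: Copper-catalysed Grignard opening of a 2,2-disubstituted epoxide is an SN2 attack at the unsubstituted CH2 terminus (future C5), so C6 keeps its configuration while the isopropenyl unit brings C4, its methyl group and C3.

**Step 3**
Reactants: 4 (2R)-1-{[tert-butyl(diphenyl)silyl]oxy}-2,4-dimethylpent-4-en-2-ol
Product: 6 (4R)-5-{[tert-butyl(diphenyl)silyl]oxy}-2,4-dimethylpentane-1,4-diol (C2 epimers), via B-alkyl-9-BBN adduct 5 (not isolated)
Conditions: 9-BBN, THF, 0 °C → rt; then NaOH, H2O2, 0 °C → rt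
Reagents that add atoms: hydrogen peroxide, OO
Why: Anti-Markovnikov hydroboration–oxidation of the 1,1-disubstituted alkene places the hydroxyl on the terminal carbon C3, and the unselectively formed C4 centre does not matter because it becomes sp2 again in step 5.

**Step 4**
Reactants: 6 (4R)-5-{[tert-butyl(diphenyl)silyl]oxy}-2,4-dimethylpentane-1,4-diol
Product: 8 (5R)-5-{[tert-butyl(diphenyl)silyl]oxymethyl}-3,5-dimethyloxolan-2-ol (lactol; anomer/C3-epimer mixture), via open-chain hydroxy aldehyde 7 (not isolated)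
Conditions: (COCl)2, DMSO, CH2Cl2, −78 °C; Et3N, −78 → 0 °C
Reagents that add atoms: none
Why: Swern oxidation can only oxidise the primary alcohol, and the resulting γ-hydroxy aldehyde closes spontaneously to the five-membered lactol without over-oxidation to a lactone.

**Step 5**
Reactants: 8 (5R)-5-{[tert-butyl(diphenyl)silyl]oxymethyl}-3,5-dimethyloxolan-2-ol
Product: 10 (R)-tert-butyl[(2,4-dimethyl-2,3-dihydrofuran-2-yl)methoxy]diphenylsilane, via anomeric mesylate 9 (not isolated)
Conditions: MsCl, Et3N (excess), CH2Cl2, −20 °C → reflux; aq. NaHCO3 work-up, Et3N-deactivated silica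
Reagents that add atoms: none
Why: Lactol dehydration through the anomeric sulfonate and its oxocarbenium ion (the method used for glycals) can only remove the C4 hydrogen, so the C3=C4 enol ether should form as a single regioisomer while the permanently basic medium protects it.

**Step 6**
Reactants: 10 (R)-tert-butyl[(2,4-dimethyl-2,3-dihydrofuran-2-yl)methoxy]diphenylsilane; 11 methyl glyoxylate
Product: 12 methyl (1S,3R,5S,7RS)-3-{[tert-butyl(diphenyl)silyl]oxymethyl}-3,5-dimethyl-2,6-dioxabicyclo[3.2.0]heptane-7-carboxylate (ring position 7 is target C2; both epimers)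
Conditions: hν (medium-pressure Hg lamp, Pyrex filter, λ > 300 nm), excess monomeric 11 (distilled from P2O5 just before use), solid K2CO3, degassed benzene at 10 °C
Reagents that add atoms: none
Why: Paternò–Büchi [2+2] photocycloaddition: the n,π* excited glyoxylate attacks with its electron-poor oxygen the nucleophilic β-carbon C4 of the enol ether, giving a 1,4-biradical whose C3 radical is stabilised by the ring oxygen, and after spin inversion C2–C3 radical recombination closes the four-membered ring. The closest known reactions are the photocycloadditions of aldehydes and α-oxo esters to 2,3-dihydrofurans, which give 2,6-dioxabicyclo[3.2.0]heptanes with the same 3-alkoxyoxetane orientation. One ring, the oxetane, is closed, by 1,4-biradical recombination, and it can only be cis-fused to the five-membered ring. C3 and C4 are therefore set as a cis pair in one event, and their absolute sense should follow from approach of the glyoxylate to the face of 10 that carries the C6 methyl group, anti to the bulky CH2OTBDPS group, while the C2 mixture is irrelevant because C2 becomes CH2 in step 7. The step needs regioselectivity (O to C4), secured by the enol-ether polarity and reinforced by the C4 methyl group, and facial selectivity, secured by the silyloxymethyl group. Long-wavelength light, a cool acid-free medium and excess monomeric 11 should hold back the thermal ene reaction and hydrolysis of the enol ether.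

**Step 7**
Reactants: 12 methyl (1S,3R,5S,7RS)-3-{[tert-butyl(diphenyl)silyl]oxymethyl}-3,5-dimethyl-2,6-dioxabicyclo[3.2.0]heptane-7-carboxylate
Product: 14 (3aS,5R,6aS)-5-{[tert-butyl(diphenyl)silyl]oxymethyl}-5,6a-dimethyltetrahydrofuro[3,2-b]furan-2(3H)-one, via ring-opened hydroxy ester 13 (not isolated)
Conditions: SmI2 (3 equiv), MeOH (5 equiv), THF–HMPA, −78 → 0 °C; then CSA (cat.), CH2Cl2, rt
Reagents that add atoms: none
Why: SmI2 reduction of an α-alkoxy ester: electron transfer to the ester and strain-assisted scission of the C2–O bond give, after a second electron transfer, a samarium enolate that methanol protonates before the β-oxygen at C3 can be expelled, and the freed C4 hydroxyl, held cis to the CH2CO2Me arm, lactonises (5-exo-trig) with loss of methanol while C3, C4 and C6 stay untouched.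

**Step 8**
Reactants: 14 (3aS,5R,6aS)-5-{[tert-butyl(diphenyl)silyl]oxymethyl}-5,6a-dimethyltetrahydrofuro[3,2-b]furan-2(3H)-one
Product: 15 (3aS,5R,6aS)-5-(hydroxymethyl)-5,6a-dimethyltetrahydrofuro[3,2-b]furan-2(3H)-one
Conditions: Bu4NF, AcOH, THF, 0 °C → rt
Reagents that add atoms: none
Why: Fluoride-induced desilylation, buffered with acetic acid so that the medium does not open the γ-lactone.

**Step 9**
Reactants: 15 (3aS,5R,6aS)-5-(hydroxymethyl)-5,6a-dimethyltetrahydrofuro[3,2-b]furan-2(3H)-one
Product: 16 (3aS,5R,6aS)-5,6a-dimethyl-2-oxohexahydrofuro[3,2-b]furan-5-carbaldehyde (C7 aldehyde)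
Conditions: Dess–Martin periodinane, CH2Cl2, 0 °C → rt
Reagents that add atoms: none
Why: Dess–Martin oxidation of the primary alcohol gives an aldehyde on the quaternary C6, which cannot enolise or epimerise.

**Step 10**
Reactants: 17 8-bromooctan-1-ol
Product: 18 {[(8-bromooctyl)oxy]methyl}benzene
Conditions: BnOC(=NH)CCl3, TfOH (cat.), cyclohexane–CH2Cl2, 0 °C → rt
Reagents that add atoms: benzyl 2,2,2-trichloroacetimidate, ClC(Cl)(Cl)C(=N)OCc1ccccc1
Why: Acid-catalysed benzylation with the trichloroacetimidate avoids an alkoxide, which would displace the primary bromide, and the benzyl group is chosen because step 13 removes it together with the alkene.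

**Step 11**
Reactants: 18 {[(8-bromooctyl)oxy]methyl}benzene
Product: 19 [8-(benzyloxy)octyl]triphenylphosphonium bromide
Conditions: PPh3, MeCN, reflux
Reagents that add atoms: triphenylphosphine, c1ccc(cc1)P(c1ccccc1)c1ccccc1
Why: SN2 quaternisation of triphenylphosphine by the unhindered primary bromide.

**Step 12**
Reactants: 16 (3aS,5R,6aS)-5,6a-dimethyl-2-oxohexahydrofuro[3,2-b]furan-5-carbaldehyde; 19 [8-(benzyloxy)octyl]triphenylphosphonium bromide
Product: 21 (3aS,5R,6aS)-5-[(1Z)-9-(benzyloxy)non-1-en-1-yl]-5,6a-dimethyltetrahydrofuro[3,2-b]furan-2(3H)-one (mainly Z; geometry irrelevant), via phosphonium ylide 20 (not isolated)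
Conditions: NaN(SiMe3)2, THF, 0 °C; then 16, −78 °C → rt
Reagents that add atoms: none
Why: Wittig olefination with a non-stabilised ylide forms C7=C8, since at −78 °C the ylide adds to the non-enolisable aldehyde much faster than it attacks or deprotonates the γ-lactone.

**Step 13**
Reactants: 21 (3aS,5R,6aS)-5-[(1Z)-9-(benzyloxy)non-1-en-1-yl]-5,6a-dimethyltetrahydrofuro[3,2-b]furan-2(3H)-one
Product: 23 (3aS,5S,6aS)-5-(9-hydroxynonyl)-5,6a-dimethyltetrahydrofuro[3,2-b]furan-2(3H)-one, via saturated benzyl ether 22 (not isolated)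
Conditions: H2 (1 atm), Pd(OH)2/C, EtOAc, rt
Reagents that add atoms: none
Why: Catalytic hydrogenation saturates C7=C8 and hydrogenolyses the benzyl ether in one operation, the neutral solvent disfavouring cleavage of the allylic C6–O bond and the lactone being inert.

**Step 14**
Reactants: 23 (3aS,5S,6aS)-5-(9-hydroxynonyl)-5,6a-dimethyltetrahydrofuro[3,2-b]furan-2(3H)-one
Product: 24 9-[(3aS,5S,6aS)-5,6a-dimethyl-2-oxohexahydrofuro[3,2-b]furan-5-yl]nonanal (C15 aldehyde)
Conditions: Dess–Martin periodinane, CH2Cl2, rt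
Reagents that add atoms: none
Why: Dess–Martin oxidation of the unhindered primary alcohol stops cleanly at the aldehyde under nearly neutral conditions.

**Step 15**
Reactants: 24 9-[(3aS,5S,6aS)-5,6a-dimethyl-2-oxohexahydrofuro[3,2-b]furan-5-yl]nonanal; 25 diethyl cinnamylphosphonate
Product: 27 plakortone P [(3aS,5S,6aS)-5,6a-dimethyl-5-[(9E,11E)-12-phenyldodeca-9,11-dien-1-yl]tetrahydrofuro[3,2-b]furan-2(3H)-one], via lithiated phosphonate 26 (not isolated)
Conditions: LiN(SiMe3)2, THF, −78 °C; then 24, −78 °C → rt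
Reagents that add atoms: none
Why: Horner–Wadsworth–Emmons olefination with the stabilised allylic phosphonate anion should form C15=C16 with E geometry (C17=C18 comes E from the reagent), and this soft anion adds to the aldehyde in preference to the lactone.

**Compound list**

1 | (S)-2-methylglycidol [(2S)-(2-methyloxiran-2-yl)methanol] | C[C@]1(CO)CO1 | starting material
2 | (R)-tert-butyl[(2-methyloxiran-2-yl)methoxy]diphenylsilane | C[C@]1(CO[Si](c2ccccc2)(c2ccccc2)C(C)(C)C)CO1 | intermediate
3 | isopropenylmagnesium bromide (prop-1-en-2-ylmagnesium bromide) | CC(=C)[Mg]Br | starting material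
4 | (2R)-1-{[tert-butyl(diphenyl)silyl]oxy}-2,4-dimethylpent-4-en-2-ol | C[C@](O)(CO[Si](c1ccccc1)(c1ccccc1)C(C)(C)C)CC(C)=C | intermediate
5 | (2R)-5-(9-borabicyclo[3.3.1]nonan-9-yl)-1-{[tert-butyl(diphenyl)silyl]oxy}-2,4-dimethylpentan-2-ol (C4 epimers; not isolated) | C[C@](O)(CO[Si](c1ccccc1)(c1ccccc1)C(C)(C)C)CC(C)CB1C2CCCC1CCC2 | intermediate
6 | (4R)-5-{[tert-butyl(diphenyl)silyl]oxy}-2,4-dimethylpentane-1,4-diol (C2 epimers) | C[C@](O)(CO[Si](c1ccccc1)(c1ccccc1)C(C)(C)C)CC(C)CO | intermediate
7 | (4R)-5-{[tert-butyl(diphenyl)silyl]oxy}-4-hydroxy-2,4-dimethylpentanal (C2 epimers; not isolated) | C[C@](O)(CO[Si](c1ccccc1)(c1ccccc1)C(C)(C)C)CC(C)C=O | intermediate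
8 | (5R)-5-{[tert-butyl(diphenyl)silyl]oxymethyl}-3,5-dimethyloxolan-2-ol (anomers and C3 epimers) | C[C@]1(CO[Si](c2ccccc2)(c2ccccc2)C(C)(C)C)CC(C)C(O)O1 | intermediate
9 | (5R)-5-{[tert-butyl(diphenyl)silyl]oxymethyl}-3,5-dimethyloxolan-2-yl methanesulfonate (not isolated) | C[C@]1(CO[Si](c2ccccc2)(c2ccccc2)C(C)(C)C)CC(C)C(OS(C)(=O)=O)O1 | intermediate
10 | (R)-tert-butyl[(2,4-dimethyl-2,3-dihydrofuran-2-yl)methoxy]diphenylsilane | C[C@]1(CO[Si](c2ccccc2)(c2ccccc2)C(C)(C)C)CC(C)=CO1 | intermediate
11 | methyl glyoxylate (methyl 2-oxoacetate) | O=CC(=O)OC | starting material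
12 | methyl (1S,3R,5S,7RS)-3-{[tert-butyl(diphenyl)silyl]oxymethyl}-3,5-dimethyl-2,6-dioxabicyclo[3.2.0]heptane-7-carboxylate | C[C@]1(CO[Si](c3ccccc3)(c3ccccc3)C(C)(C)C)C[C@]2(C)OC(C(=O)OC)[C@@H]2O1 | intermediate
13 | methyl 2-[(2S,3S,5R)-5-{[tert-butyl(diphenyl)silyl]oxymethyl}-3-hydroxy-3,5-dimethyloxolan-2-yl]acetate (not isolated) | C[C@]1(CO[Si](c2ccccc2)(c2ccccc2)C(C)(C)C)C[C@](C)(O)[C@H](CC(=O)OC)O1 | intermediate
14 | (3aS,5R,6aS)-5-{[tert-butyl(diphenyl)silyl]oxymethyl}-5,6a-dimethyltetrahydrofuro[3,2-b]furan-2(3H)-one | C[C@]1(CO[Si](c3ccccc3)(c3ccccc3)C(C)(C)C)C[C@]2(C)OC(=O)C[C@@H]2O1 | intermediate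
15 | (3aS,5R,6aS)-5-(hydroxymethyl)-5,6a-dimethyltetrahydrofuro[3,2-b]furan-2(3H)-one | C[C@]1(CO)C[C@]2(C)OC(=O)C[C@@H]2O1 | intermediate
16 | (3aS,5R,6aS)-5,6a-dimethyl-2-oxohexahydrofuro[3,2-b]furan-5-carbaldehyde | C[C@]1(C=O)C[C@]2(C)OC(=O)C[C@@H]2O1 | intermediate
17 | 8-bromooctan-1-ol | OCCCCCCCCBr | starting material
18 | {[(8-bromooctyl)oxy]methyl}benzene | BrCCCCCCCCOCc1ccccc1 | intermediate
19 | [8-(benzyloxy)octyl]triphenylphosphonium bromide | [Br-].C(CCCCCCCOCc1ccccc1)[P+](c1ccccc1)(c1ccccc1)c1ccccc1 | intermediate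
20 | [8-(benzyloxy)octylidene]triphenylphosphorane (not isolated) | C(CCCCCCCOCc1ccccc1)=P(c1ccccc1)(c1ccccc1)c1ccccc1 | intermediate
21 | (3aS,5R,6aS)-5-[(1Z)-9-(benzyloxy)non-1-en-1-yl]-5,6a-dimethyltetrahydrofuro[3,2-b]furan-2(3H)-one | C[C@]1(/C=C\CCCCCCCOCc3ccccc3)C[C@]2(C)OC(=O)C[C@@H]2O1 | intermediate
22 | (3aS,5S,6aS)-5-[9-(benzyloxy)nonyl]-5,6a-dimethyltetrahydrofuro[3,2-b]furan-2(3H)-one (not isolated) | C[C@]1(CCCCCCCCCOCc3ccccc3)C[C@]2(C)OC(=O)C[C@@H]2O1 | intermediate
23 | (3aS,5S,6aS)-5-(9-hydroxynonyl)-5,6a-dimethyltetrahydrofuro[3,2-b]furan-2(3H)-one | C[C@]1(CCCCCCCCCO)C[C@]2(C)OC(=O)C[C@@H]2O1 | intermediate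
24 | 9-[(3aS,5S,6aS)-5,6a-dimethyl-2-oxohexahydrofuro[3,2-b]furan-5-yl]nonanal | C[C@]1(CCCCCCCCC=O)C[C@]2(C)OC(=O)C[C@@H]2O1 | intermediate
25 | diethyl cinnamylphosphonate (diethyl [(2E)-3-phenylprop-2-en-1-yl]phosphonate) | CCOP(=O)(C/C=C/c1ccccc1)OCC | starting material
26 | lithium salt of diethyl cinnamylphosphonate (not isolated) | [Li+].CCOP(=O)([CH-]/C=C/c1ccccc1)OCC | intermediate
27 | plakortone P [(3aS,5S,6aS)-5,6a-dimethyl-5-[(9E,11E)-12-phenyldodeca-9,11-dien-1-yl]tetrahydrofuro[3,2-b]furan-2(3H)-one] | C[C@]1(CCCCCCCC/C=C/C=C/c2ccccc2)C[C@]2(C)OC(=O)C[C@@H]2O1 | target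

Total step count: 15. Longest linear sequence: 13 steps (steps 1–9 and 12–15, from 1).

**Steps most likely to fail**

Step 6. The excited glyoxylate may attack the face syn to the silyloxymethyl group, the orientation may partly reverse to the acetal-type oxetane, or allylic hydrogen abstraction and ene-type addition may compete with cycloaddition. The fallback is thermal, sets out from 10 and comes back at 14, so it also replaces step 7. Dichloroketene (Cl3CCOCl, Zn–Cu couple, Et2O–DME, rt) should add to the enol ether in a [2+2] cycloaddition. Its carbonyl carbon should bond to the nucleophilic C4 and its CCl2 carbon to the oxygen-bearing C3. The sterically demanding ketene should approach anti to the CH2OTBDPS group and give the cis-fused (1R,3R,5S)-3-{[tert-butyl(diphenyl)silyl]oxymethyl}-7,7-dichloro-3,5-dimethyl-2-oxabicyclo[3.2.0]heptan-6-one F1. Zinc in acetic acid should remove both chlorines to give (1S,3R,5S)-3-{[tert-butyl(diphenyl)silyl]oxymethyl}-3,5-dimethyl-2-oxabicyclo[3.2.0]heptan-6-one F2. Baeyer–Villiger oxidation (mCPBA, NaHCO3, CH2Cl2) should then insert oxygen next to the more substituted migrating carbon C4 with retention and deliver lactone 14.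

Step 7. The samarium enolate may expel the β-oxygen at C3 and open the tetrahydrofuran ring, or electron transfer may be incomplete and leave unopened oxetane. The fallback replaces electron transfer by polar opening followed by radical reduction; it sets out from 12 and comes back at 14. About one equivalent of PhSeNa (from PhSeSePh and NaBH4 in EtOH, buffered with AcOH) should open the oxetane by SN2 attack at C2, the only accessible and carbonyl-activated carbon, as selenide does at the α-carbon of α,β-epoxy esters. This should give methyl 2-[(2R,3S,5R)-5-{[tert-butyl(diphenyl)silyl]oxymethyl}-3-hydroxy-3,5-dimethyloxolan-2-yl]-2-(phenylselanyl)acetate F3. Catalytic CSA should lactonise it to (3aR,5R,6aS)-5-{[tert-butyl(diphenyl)silyl]oxymethyl}-5,6a-dimethyl-3-(phenylselanyl)tetrahydrofuro[3,2-b]furan-2(3H)-one F4. Bu3SnH with AIBN (toluene, 80 °C) should replace selenium by hydrogen through an α-acyl radical, which does not eliminate the β-oxygen, and return 14.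

Step 5. Elimination of the anomeric sulfonate may be incomplete, the lactol may condense with itself, or the acid-labile trisubstituted enol ether may rehydrate during work-up. The fallback separates activation from elimination; it sets out from 8 and comes back at 10. MeOH with catalytic PPTS should convert the lactol into the methyl acetal tert-butyl{[(2R)-5-methoxy-2,4-dimethyloxolan-2-yl]methoxy}diphenylsilane F5. Me3SiOTf with i-Pr2NEt (CH2Cl2, −20 °C → rt) should then ionise the acetal and remove the C4 proton under anhydrous, permanently basic conditions, a known acetal-to-enol-ether conversion, to give 10.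

**Further compounds**

F1 | step 6 | (1R,3R,5S)-3-{[tert-butyl(diphenyl)silyl]oxymethyl}-7,7-dichloro-3,5-dimethyl-2-oxabicyclo[3.2.0]heptan-6-one | C[C@]1(CO[Si](c3ccccc3)(c3ccccc3)C(C)(C)C)C[C@]2(C)C(=O)C(Cl)(Cl)[C@@H]2O1
F2 | step 6 | (1S,3R,5S)-3-{[tert-butyl(diphenyl)silyl]oxymethyl}-3,5-dimethyl-2-oxabicyclo[3.2.0]heptan-6-one | C[C@]1(CO[Si](c3ccccc3)(c3ccccc3)C(C)(C)C)C[C@]2(C)C(=O)C[C@@H]2O1
F3 | step 7 | methyl 2-[(2R,3S,5R)-5-{[tert-butyl(diphenyl)silyl]oxymethyl}-3-hydroxy-3,5-dimethyloxolan-2-yl]-2-(phenylselanyl)acetate (epimers at the selenium-bearing carbon) | C[C@]1(CO[Si](c2ccccc2)(c2ccccc2)C(C)(C)C)C[C@](C)(O)[C@H](C([Se]c2ccccc2)C(=O)OC)O1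
F4 | step 7 | (3aR,5R,6aS)-5-{[tert-butyl(diphenyl)silyl]oxymethyl}-5,6a-dimethyl-3-(phenylselanyl)tetrahydrofuro[3,2-b]furan-2(3H)-one (C3 epimers) | C[C@]1(CO[Si](c3ccccc3)(c3ccccc3)C(C)(C)C)C[C@]2(C)OC(=O)C([Se]c3ccccc3)[C@@H]2O1
F5 | step 5 | tert-butyl{[(2R)-5-methoxy-2,4-dimethyloxolan-2-yl]methoxy}diphenylsilane (anomers and C4 epimers) | C[C@]1(CO[Si](c2ccccc2)(c2ccccc2)C(C)(C)C)CC(C)C(OC)O1
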